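**Retrosynthetic overview**

1. The lactam ring is attached last: Negishi coupling at C12–C13 of a C12 iodide with the enol triflate of N-Boc-tetramic acid. The 6β-acetate comes from hydride reduction of a C6 ketone, and C12 from an ester.
2. Ring B is closed in one operation from an acyclic enol ester. The acyl carbon C6 of β-cyclogeranic acid first sits on O9 of a β-keto ester enol; SmI2 moves it to C7 (bond C6–C7) and then joins C9 to C10 by ketyl addition to the enone just formed.
3. Enabling feature: in ring B the two oxygen-bearing carbons C6 and C9 stand 1,4 to each other, C7 is β to C9 and C10 is β to C6. O9 can therefore carry C6 as an ester before ring B exists, and each new bond joins a carbonyl carbon to the β-carbon of the other carbonyl.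
4. Ring order: ring A is bought (β-cyclocitral), ring B is made in the key step, the lactam ring is bought and attached at the end.
5. Stereocontrol: C8 comes from methyl (R)-3-hydroxy-2-methylpropanoate; C9, C10 and C5 are set in the key step; C6 is set by reduction.

Key step: step 7

Remark: positions are numbered as in labdanes (ring A = C1–C5 and C10; ring B = C5–C10; C17 = methyl on C8; C20 = methyl on C10; C11–C12 = link to the lactam carbons C13–C16).

**Step 1**
Reactants: 1 β-cyclocitral (2,6,6-trimethylcyclohex-1-ene-1-carbaldehyde)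
Product: 2 β-cyclogeranic acid (2,6,6-trimethylcyclohex-1-ene-1-carboxylic acid)
Conditions: NaClO2, NaH2PO4, 2-methyl-2-butene, t-BuOH/H2O, rt
Reagents that add atoms: sodium chlorite, [Na+].[O-]Cl=O
Why: Pinnick oxidation should convert the hindered enal to the acid without touching the tetrasubstituted alkene; no stereocenter is formed.

**Step 2**
Reactants: 3 methyl (R)-3-hydroxy-2-methylpropanoate
Product: 4 methyl (R)-3-[(tert-butyldimethylsilyl)oxy]-2-methylpropanoate
Conditions: TBSCl, imidazole, DMF, rt
Reagents that add atoms: tert-butyldimethylsilyl chloride, CC(C)(C)[Si](C)(C)Cl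
Why: Silyl ether formation protects the future C7 oxygen so that the C8 stereocenter can be carried through the Claisen condensation.

**Step 3**
Reactants: 4 methyl (R)-3-[(tert-butyldimethylsilyl)oxy]-2-methylpropanoate
Product: 5 ethyl (R)-5-[(tert-butyldimethylsilyl)oxy]-4-methyl-3-oxopentanoate
Conditions: EtOAc, LiN(SiMe3)2, THF, −78 °C; then 4, −78 to −40 °C; AcOH
Reagents that add atoms: ethyl acetate, CCOC(C)=O
Why: Crossed Claisen condensation with the lithium enolate of ethyl acetate gives the β-keto ester, whose immediate deprotonation at C11 should shield the α-stereocenter C8 from epimerization.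

**Step 4**
Reactants: 2 β-cyclogeranic acid; 5 ethyl (R)-5-[(tert-butyldimethylsilyl)oxy]-4-methyl-3-oxopentanoate
Product: 7 ethyl (2Z,4R)-5-[(tert-butyldimethylsilyl)oxy]-4-methyl-3-[(2,6,6-trimethylcyclohex-1-ene-1-carbonyl)oxy]pent-2-enoate, via acid chloride 6 (not isolated)
Conditions: 2, (COCl)2, DMF (cat.), CH2Cl2, 0 °C to rt, then evaporation; 5, NaH, Et2O, 0 °C, then 6, 0 °C to rt
Reagents that add atoms: none
Why: O-acylation of the chelated sodium enolate of the β-keto ester by the very hindered acid chloride (C-acylation is sterically disfavoured) should give the Z enol ester, with the acyloxy group cis to CO2Et and C8 untouched.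

**Step 5**
Reactants: 7 ethyl (2Z,4R)-5-[(tert-butyldimethylsilyl)oxy]-4-methyl-3-[(2,6,6-trimethylcyclohex-1-ene-1-carbonyl)oxy]pent-2-enoate
Product: 8 ethyl (2Z,4R)-5-hydroxy-4-methyl-3-[(2,6,6-trimethylcyclohex-1-ene-1-carbonyl)oxy]pent-2-enoate
Conditions: HF·pyridine, THF, 0 °C
Reagents that add atoms: none
Why: Fluoride desilylation in a mildly acidic medium should free the primary alcohol while the base-labile, hindered enol ester stays in place.

**Step 6**
Reactants: 8 ethyl (2Z,4R)-5-hydroxy-4-methyl-3-[(2,6,6-trimethylcyclohex-1-ene-1-carbonyl)oxy]pent-2-enoate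
Product: 9 ethyl (2Z,4S)-5-iodo-4-methyl-3-[(2,6,6-trimethylcyclohex-1-ene-1-carbonyl)oxy]pent-2-enoate (same arrangement at C8; the descriptor changes because CH2I outranks the enol carbon)
Conditions: PPh3, I2, imidazole (premixed), CH2Cl2, 0 °C
Reagents that add atoms: iodine, II
Why: Appel iodination replaces the primary hydroxyl by SN2 at C7 under neutral conditions, so neither C8 nor the enol ester should be affected.

**Step 7**
Reactants: 9 ethyl (2Z,4S)-5-iodo-4-methyl-3-[(2,6,6-trimethylcyclohex-1-ene-1-carbonyl)oxy]pent-2-enoate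
Product: 11 ethyl 2-[(1R,2R,4aS,8aS)-1-hydroxy-2,5,5,8a-tetramethyl-4-oxodecahydronaphthalen-1-yl]acetate, via diketo ester 10 (not isolated)
Conditions: SmI2 (6 equiv), Fe(dbm)3 (3 mol %, dbm = dibenzoylmethanate), THF, −30 to 0 °C; then MeOH (10 equiv), −78 °C to rt
Reagents that add atoms: none
Why: Proposed new method: samarium diiodide should reduce the C7–I bond to the primary alkylsamarium, which attacks the enol-ester carbonyl C6 through a five-membered transition state (intramolecular nucleophilic acyl substitution); collapse expels the chelated samarium enolate of the β-keto ester, so the acyl group moves from O9 to C7 and diketo ester 10 forms in the flask. After protonation by MeOH the chelation-activated C9 carbonyl is reduced to the ketyl, which adds to C10, the β-carbon of the new enone, and the α-keto radical is reduced to the enolate and protonated at C5. The closest known reactions are the samarium diiodide sequence of intramolecular nucleophilic acyl substitution followed by ketyl–olefin cyclization of halo esters, and the chelation-controlled ketyl–olefin cyclizations of β-keto esters; new here are the enol ester as acyl donor and the closure onto a tetrasubstituted enone. Ring B closes 6-endo-trig, the polarity-matched mode (nucleophilic ketyl on the enone β-carbon), whereas 5-exo attack at C5 is mismatched. For C10, the C5=C10 bond lies in ring A, so C20 must become axial on ring B and the C8 methyl stays equatorial in the chair to avoid it, which fixes the face of C10 that is attacked; for C9, without HMPA trivalent samarium can bridge O9 and the enone oxygen O6, which is possible only with O9 axial and anti to C20 and leaves the C11 arm equatorial; for C5, axial protonation anti to C20 and the 4β-methyl gives the trans ring fusion. The step needs acyl transfer to outrun simple reduction and to occur at C6 and not at the ester carbon C12, which the easily reduced primary iodide, the activated enol-ester carbonyl and the Z geometry (CO2Et held away from C7) should secure.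

**Step 8**
Reactants: 11 ethyl 2-[(1R,2R,4aS,8aS)-1-hydroxy-2,5,5,8a-tetramethyl-4-oxodecahydronaphthalen-1-yl]acetate
Product: 12 (1R,2R,4R,4aS,8aS)-1-(2-hydroxyethyl)-2,5,5,8a-tetramethyldecahydronaphthalene-1,4-diol
Conditions: LiAlH4, THF, 0 °C; then H2O
Reagents that add atoms: none
Why: Hydride reduction turns the ester into the C12 alcohol and the C6 ketone into the axial 6β-alcohol, because the β face of C6 is blocked by the syn-axial C20 and 4β methyls and hydride should arrive from the α face.

**Step 9**
Reactants: 12 (1R,2R,4R,4aS,8aS)-1-(2-hydroxyethyl)-2,5,5,8a-tetramethyldecahydronaphthalene-1,4-diol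
Product: 13 (1R,2R,4R,4aS,8aS)-1-(2-iodoethyl)-2,5,5,8a-tetramethyldecahydronaphthalene-1,4-diol
Conditions: PPh3, I2, imidazole, CH2Cl2, 0 °C
Reagents that add atoms: iodine, II
Why: Appel iodination should be selective for the unhindered primary C12 hydroxyl over the axial secondary 6-OH and the tertiary 9-OH.

**Step 10**
Reactants: 13 (1R,2R,4R,4aS,8aS)-1-(2-iodoethyl)-2,5,5,8a-tetramethyldecahydronaphthalene-1,4-diol
Product: 14 (1R,3R,4R,4aS,8aS)-4-hydroxy-4-(2-iodoethyl)-3,4a,8,8-tetramethyldecahydronaphthalen-1-yl acetate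
Conditions: Ac2O, Et3N, DMAP (cat.), CH2Cl2, rt
Reagents that add atoms: acetic anhydride, CC(=O)OC(C)=O
Why: DMAP-catalysed acetylation should esterify the secondary 6β-hydroxyl, while the tertiary 9-hydroxyl is too hindered to react.

**Step 11**
Reactants: 15 tert-butyl 2,4-dioxopyrrolidine-1-carboxylate (N-Boc-tetramic acid)
Product: 16 tert-butyl 2-oxo-4-[(trifluoromethanesulfonyl)oxy]-2,5-dihydro-1H-pyrrole-1-carboxylate
Conditions: Tf2O, i-Pr2NEt, CH2Cl2, −78 °C
Reagents that add atoms: trifluoromethanesulfonic anhydride, O=S(=O)(OS(=O)(=O)C(F)(F)F)C(F)(F)F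
Why: O-triflation of the enol form of the vinylogous acid gives the C13 electrophile with the ring double bond already in place.

**Step 12**
Reactants: 14 (1R,3R,4R,4aS,8aS)-4-hydroxy-4-(2-iodoethyl)-3,4a,8,8-tetramethyldecahydronaphthalen-1-yl acetate; 16 tert-butyl 2-oxo-4-[(trifluoromethanesulfonyl)oxy]-2,5-dihydro-1H-pyrrole-1-carboxylate
Product: 18 tert-butyl 4-{2-[(1R,2R,4R,4aS,8aS)-4-(acetyloxy)-1-hydroxy-2,5,5,8a-tetramethyldecahydronaphthalen-1-yl]ethyl}-2-oxo-2,5-dihydro-1H-pyrrole-1-carboxylate, via alkylzinc iodide 17 (not isolated)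
Conditions: 14, Zn dust, LiCl, THF, 40 °C; then 16, Pd(PPh3)4 (5 mol %), THF, 50 °C
Reagents that add atoms: none
Why: Zinc insertion into the primary iodide followed by Negishi coupling with the activated enol triflate joins C12 to C13; alkylzinc iodides tolerate the acetate and the hindered tertiary hydroxyl.

**Step 13**
Reactants: 18 tert-butyl 4-{2-[(1R,2R,4R,4aS,8aS)-4-(acetyloxy)-1-hydroxy-2,5,5,8a-tetramethyldecahydronaphthalen-1-yl]ethyl}-2-oxo-2,5-dihydro-1H-pyrrole-1-carboxylate
Product: 19 (1R,3R,4R,4aS,8aS)-4-hydroxy-3,4a,8,8-tetramethyl-4-[2-(5-oxo-2,5-dihydro-1H-pyrrol-3-yl)ethyl]decahydronaphthalen-1-yl acetate (target)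
Conditions: CF3CO2H, CH2Cl2, 0 °C
Reagents that add atoms: none
Why: Acidolysis of the acyl carbamate should free the lactam N–H at low temperature before the tertiary alcohol or the acetate can react.

**Compound list**

1 | β-cyclocitral (2,6,6-trimethylcyclohex-1-ene-1-carbaldehyde) | CC1=C(C=O)C(C)(C)CCC1 | starting material
2 | β-cyclogeranic acid (2,6,6-trimethylcyclohex-1-ene-1-carboxylic acid) | CC1=C(C(=O)O)C(C)(C)CCC1 | intermediate
3 | methyl (R)-3-hydroxy-2-methylpropanoate | COC(=O)[C@H](C)CO | starting material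
4 | methyl (R)-3-[(tert-butyldimethylsilyl)oxy]-2-methylpropanoate | COC(=O)[C@H](C)CO[Si](C)(C)C(C)(C)C | intermediate
5 | ethyl (R)-5-[(tert-butyldimethylsilyl)oxy]-4-methyl-3-oxopentanoate | CCOC(=O)CC(=O)[C@H](C)CO[Si](C)(C)C(C)(C)C | intermediate
6 | 2,6,6-trimethylcyclohex-1-ene-1-carbonyl chloride | CC1=C(C(=O)Cl)C(C)(C)CCC1 | intermediate
7 | ethyl (2Z,4R)-5-[(tert-butyldimethylsilyl)oxy]-4-methyl-3-[(2,6,6-trimethylcyclohex-1-ene-1-carbonyl)oxy]pent-2-enoate | CCOC(=O)/C=C(\OC(=O)C1=C(C)CCCC1(C)C)[C@H](C)CO[Si](C)(C)C(C)(C)C | intermediate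
8 | ethyl (2Z,4R)-5-hydroxy-4-methyl-3-[(2,6,6-trimethylcyclohex-1-ene-1-carbonyl)oxy]pent-2-enoate | CCOC(=O)/C=C(\OC(=O)C1=C(C)CCCC1(C)C)[C@H](C)CO | intermediate
9 | ethyl (2Z,4S)-5-iodo-4-methyl-3-[(2,6,6-trimethylcyclohex-1-ene-1-carbonyl)oxy]pent-2-enoate | CCOC(=O)/C=C(\OC(=O)C1=C(C)CCCC1(C)C)[C@H](C)CI | intermediate
10 | ethyl (4R)-4-methyl-3,6-dioxo-6-(2,6,6-trimethylcyclohex-1-en-1-yl)hexanoate | CCOC(=O)CC(=O)[C@H](C)CC(=O)C1=C(C)CCCC1(C)C | intermediate
11 | ethyl 2-[(1R,2R,4aS,8aS)-1-hydroxy-2,5,5,8a-tetramethyl-4-oxodecahydronaphthalen-1-yl]acetate | O=C1C[C@@H](C)[C@](O)(CC(=O)OCC)[C@@]2(C)CCCC(C)(C)[C@H]12 | intermediate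
12 | (1R,2R,4R,4aS,8aS)-1-(2-hydroxyethyl)-2,5,5,8a-tetramethyldecahydronaphthalene-1,4-diol | O[C@@H]1C[C@@H](C)[C@](O)(CCO)[C@@]2(C)CCCC(C)(C)[C@H]12 | intermediate
13 | (1R,2R,4R,4aS,8aS)-1-(2-iodoethyl)-2,5,5,8a-tetramethyldecahydronaphthalene-1,4-diol | O[C@@H]1C[C@@H](C)[C@](O)(CCI)[C@@]2(C)CCCC(C)(C)[C@H]12 | intermediate
14 | (1R,3R,4R,4aS,8aS)-4-hydroxy-4-(2-iodoethyl)-3,4a,8,8-tetramethyldecahydronaphthalen-1-yl acetate | CC(=O)O[C@@H]1C[C@@H](C)[C@](O)(CCI)[C@@]2(C)CCCC(C)(C)[C@H]12 | intermediate
15 | tert-butyl 2,4-dioxopyrrolidine-1-carboxylate | CC(C)(C)OC(=O)N1CC(=O)CC1=O | starting material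
16 | tert-butyl 2-oxo-4-[(trifluoromethanesulfonyl)oxy]-2,5-dihydro-1H-pyrrole-1-carboxylate | CC(C)(C)OC(=O)N1CC(OS(=O)(=O)C(F)(F)F)=CC1=O | intermediate
17 | iodo{2-[(1R,2R,4R,4aS,8aS)-4-(acetyloxy)-1-hydroxy-2,5,5,8a-tetramethyldecahydronaphthalen-1-yl]ethyl}zinc | CC(=O)O[C@@H]1C[C@@H](C)[C@](O)(CC[Zn]I)[C@@]2(C)CCCC(C)(C)[C@H]12 | intermediate
18 | tert-butyl 4-{2-[(1R,2R,4R,4aS,8aS)-4-(acetyloxy)-1-hydroxy-2,5,5,8a-tetramethyldecahydronaphthalen-1-yl]ethyl}-2-oxo-2,5-dihydro-1H-pyrrole-1-carboxylate | CC(=O)O[C@@H]1C[C@@H](C)[C@](O)(CCC2=CC(=O)N(C(=O)OC(C)(C)C)C2)[C@@]2(C)CCCC(C)(C)[C@H]12 | intermediate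
19 | (1R,3R,4R,4aS,8aS)-4-hydroxy-3,4a,8,8-tetramethyl-4-[2-(5-oxo-2,5-dihydro-1H-pyrrol-3-yl)ethyl]decahydronaphthalen-1-yl acetate | CC(=O)O[C@@H]1C[C@@H](C)[C@](O)(CCC2=CC(=O)NC2)[C@@]2(C)CCCC(C)(C)[C@H]12 | target

**Step count and risks**

Total step count: 13. Longest linear sequence: 11 steps (steps 2 to 10, 12 and 13, from methyl (R)-3-hydroxy-2-methylpropanoate).

Steps most likely to fail:

Step 7 (Proposed new method). The alkylsamarium may be protonated before acyl transfer, or the iodide may simply be reduced. The crowded ketyl may be reduced to the alcohol instead of closing onto the tetrasubstituted C10. Facial selectivity at C9 may be poor if the metal does not bridge O9 and O6. Fallback: the two bond formations are separated and run with known chemistry, setting out from 9 and coming back at 11. Iodine–lithium exchange on 9 (t-BuLi, 2 equiv, Et2O/pentane, −100 °C) should trigger the known anionic oxygen-to-carbon acyl migration of lithioalkyl esters and give diketo ester 10, now isolated after an acidic quench. 10 is then closed to 11 in its own step under the established conditions for chelated β-keto ester ketyls (SmI2, MeOH, THF, −78 °C), where concentration and proton source can be tuned for the ring closure alone. This detour makes no new compound (F0).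

Step 4. Acylation may take place at carbon C11 in place of oxygen, or the E enol ester may form, which would later let C7 reach the ester carbon C12. Fallback: the enol ester is built by addition of the acid to an alkyne, setting out from 5 and 2 and coming back at 7. Ketone 5 is converted (NaH, Tf2O, Et2O, 0 °C) to the Z enol triflate ethyl (2Z,4R)-5-[(tert-butyldimethylsilyl)oxy]-4-methyl-3-[(trifluoromethanesulfonyl)oxy]pent-2-enoate F1. Anti elimination (LiN(SiMe3)2, THF, −78 °C) gives the ynoate ethyl (4S)-5-[(tert-butyldimethylsilyl)oxy]-4-methylpent-2-ynoate F2. Gold-catalysed anti addition of acid 2 across the triple bond (Ph3PAuCl, AgOTf, toluene, 60 °C) should place the carboxylate on C9 cis to CO2Et and so give 7 as the Z isomer only.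

Step 12. The alkylzinc may be protonated by the neighbouring tertiary hydroxyl, or transmetalation of the hindered chain may be slow, so that reduction or elimination of the iodide wins. Fallback: the lactam ring is built on the chain by a radical route, setting out from 14 and coming back at 19. Giese addition of the C12 radical from 14 ((Me3Si)3SiH, AIBN, toluene, 80 °C) to methyl 4-[(tert-butoxycarbonyl)amino]but-2-ynoate should give methyl (2Z)-5-[(1R,2R,4R,4aS,8aS)-4-(acetyloxy)-1-hydroxy-2,5,5,8a-tetramethyldecahydronaphthalen-1-yl]-3-{[(tert-butoxycarbonyl)amino]methyl}pent-2-enoate F3, formed together with its E isomer. Removal of the Boc group (CF3CO2H, CH2Cl2, 0 °C) and neutralisation should let the amine close onto the ester, with the E isomer equilibrating on warming, to give 19 directly.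

**Further compounds**

F0 | step 7 | none | none
F1 | step 4 | ethyl (2Z,4R)-5-[(tert-butyldimethylsilyl)oxy]-4-methyl-3-[(trifluoromethanesulfonyl)oxy]pent-2-enoate | CCOC(=O)/C=C(\OS(=O)(=O)C(F)(F)F)[C@H](C)CO[Si](C)(C)C(C)(C)C
F2 | step 4 | ethyl (4S)-5-[(tert-butyldimethylsilyl)oxy]-4-methylpent-2-ynoate | CCOC(=O)C#C[C@H](C)CO[Si](C)(C)C(C)(C)C
F3 | step 12 | methyl (2Z)-5-[(1R,2R,4R,4aS,8aS)-4-(acetyloxy)-1-hydroxy-2,5,5,8a-tetramethyldecahydronaphthalen-1-yl]-3-{[(tert-butoxycarbonyl)amino]methyl}pent-2-enoate | CC(=O)O[C@@H]1C[C@@H](C)[C@](O)(CC/C(CNC(=O)OC(C)(C)C)=C/C(=O)OC)[C@@]2(C)CCCC(C)(C)[C@H]12
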